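At early times Monday's flask and Sunday's flask looked alike: at 1.50 min each read 19 % product. The two differed in the coupling partner charged, and I wanted to know what that difference was worth.

in all of them: substrate 0.21 M; free catalyst 0.1 mol%
- Monday's: coupling partner 2.5 equiv; the very flask that is asked about, followed so far
- Sunday's: coupling partner 1.7 equiv; run made earlier
- flask: coupling partner 2.50 equiv

- Monday's (time / min: product / %): 1.50: 19; 3.00: 33; 5.00: 48; 6.00: 55
- Sunday's (time / min: product / %): 1.50: 19; 4.00: 39; 10.0: 54; 20.0: 70

(readings scatter by 2 percentage points)

- apparent order in coupling partner when 30 % of the substrate are converted (percent change of the rate of making product for one percent more coupling partner charged)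
- apparent order in free catalyst when 30 % of the substrate are converted (percent change of the rate of making product for one percent more free catalyst charged)

My bench rule was pseudo-first-order behaviour with the coupling partner in excess: the constant k = ln(1/(1 − x))/t, with x the fraction converted, should stay put. Monday's flask gave 0.133 min⁻¹ at 3.00 min and Sunday's gave 0.124 min⁻¹ at 4.00 min. The rule broke in Sunday's flask, though: between 10.0 min and 20.0 min the constant read 0.0427 min⁻¹, less than the earlier value.

For the order I took logarithms. The charges stood in the ratio 1.47, and the slope of ln k against ln [coupling partner] across the two flasks came to 0.200. A reading's scatter of 2 percentage points moved ln k by 7.45 % in Monday's flask and 6.63 % in Sunday's. Combining these and dividing by the logarithm of the charge ratio gave the width of the pair, the error in an order read from two runs: 0.259. So my reading was 0.200 give or take 0.259. The loading of free catalyst was the same in both flasks, so the pair gave no slope for it.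

The forecast put the order in coupling partner at 0.1, lower than my slope, on the ground that “the dependence on coupling partner is saturating or switching”. Its order of 1 in free catalyst was a separate matter: since that order had not been tested, the forecast offered it as a guess for a catalyst-limited step.

    catalyst intermediate C → catalyst intermediate D (k = 23.0 s⁻¹)
    catalyst intermediate D → free catalyst + product (k = 12.0 s⁻¹)
    substrate + catalyst intermediate B ⇌ catalyst intermediate C (K = 3.70 M⁻¹, k = 76.0 M⁻¹ s⁻¹)
    free catalyst ⇌ dormant form (K = 19.0, k = 0.0170 s⁻¹)
    coupling partner + free catalyst → catalyst intermediate A (k = 30.0 M⁻¹ s⁻¹)
    catalyst intermediate A → by-product + catalyst intermediate B (k = 17.0 s⁻¹)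

The flask gave 0.68 in coupling partner and 1.4 in free catalyst. By 3.00 min, close to the moment asked about, the dormant form held 37.8 % of the catalyst charged to this flask. Measured in the width of the pair, the order of 0.68 stands 2.63 widths from zero.

(The earlier runs and the new flask come from a simulation with constants of no real substance; scatter was added.)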